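Over 3.00 h of stirring, the green and grey flasks lose their substrates at nearly one pace, although grey holds twice the free catalyst of green.

common to all: left-handed substrate 0.30 M; right-handed substrate 0.30 M; racemization catalyst 1.5 mM

| run | solid reagent | free catalyst | remark | time |
|---|---|---|---|---|
| green | 0.66 M | 2.2 mM | run made earlier |  |
| grey | 0.66 M | 4.5 mM | run made earlier |  |
| south-east | 0.660 M | 3.0 mM |  | 4.0 h |
| south | 0.660 M | 1.5 mM |  | 4.0 h |

- green (time / h: right-handed substrate / %, left-handed substrate / %): 0.250: 49, 46; 0.333: 50, 51; 0.667: 47, 46; 1.00: 46, 45; 1.50: 41, 42; 3.00: 33, 32
- grey (time / h: right-handed substrate / %, left-handed substrate / %): 0.500: 50, 47; 1.00: 46, 42; 1.33: 42, 43; 2.00: 38, 36; 2.50: 34, 33; 3.00: 33, 31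

(each reading ± 1.5 percentage points)

- free catalyst is single-handed; left-handed substrate and right-handed substrate are mirror images of each other, charged as a racemate, each of them at the stated concentration
- solid, in amounts per volume of the solution: solid reagent
- the earlier runs were read with a standard deviation of 1.5 percentage points
- at the start none of the solid reagent is in solution
- an excess is the difference of the two amounts in percent of their sum
- an excess is below zero if the other one leads

* which of the two ends with the higher excess of right-handed substrate over left-handed substrate among what is left of the two ("neither" if they lie within 2 percentage points) (south-east / south / neither)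
* excess of right-handed substrate over left-handed substrate among what is left of the two at the end, south-east
* excess of right-handed substrate over left-handed substrate among what is left of the two at the end, south

Read down the rows. At 1.00 h the two substrates together stand at 91.0% in green and 88.0% in grey; at 3.00 h they stand at 65.0% and 64.0%. Such a sum scatters by 2.1 percentage points, so the rows barely part the two runs. The loss looks zero-order, with its rate-limiting step outside the catalysis.

Green gives the loss rate w, the fraction of the charged pair consumed per hour, 0.117 h⁻¹. Integrating dn/dt = −w gives the remaining fraction n = 1 − w·t, which is 53.3% at 4.0 h for south-east and south alike. For south this is an extrapolation, since its 1.5 mM of free catalyst lies below green's 2.2 mM.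

Now read column against column, over both runs. Right-handed minus left-handed averages d = 1.3 points, give or take 0.61 points. If that gap holds while the pool shrinks, the excess is d/n = 2.34%, give or take 1.14%, in both flasks, so neither leads.

The forecast gives 2.5% for south-east, slightly above this reckoning, 2.3% for south, and neither for the lead: “Catalyst loading therefore largely cancels.”

The flasks end at 0.403% in south-east and 0.529% in south, so the answer is neither.

    partner + racemization catalyst → spent catalyst (k = 0.500 M⁻¹ min⁻¹)
    solid reagent ⇌ partner, rate k2*(cs2 - [partner]) while solid is left; crystals form when [partner] > cs2 (solubility = 0.0510 M, k = 0.0270 min⁻¹)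
    partner + free catalyst + left-handed substrate → free catalyst + left-handed product (k = 180 M⁻² min⁻¹)
    left-handed substrate + racemization catalyst ⇌ right-handed substrate + racemization catalyst, rate k4*[racemization catalyst]*[left-handed substrate] forward; the back reaction follows from the equilibrium constant (k = 210 M⁻¹ min⁻¹)
    left-handed product ⇌ right-handed product (k = 3.50 × 10⁻⁴ min⁻¹)
    partner + free catalyst + right-handed substrate → free catalyst + right-handed product (k = 88.0 M⁻² min⁻¹)

Both substrate pools are nearly racemic at the end; the forward half-life of left-handed substrate by racemization, as charged in south-east, is 2.2 min, shorter than the 4.0 h run. Against the line's 53.3%, south-east holds 53.5% of the pair and south 59.2%. A neighbouring flask is south with 2.6 M of solid reagent. Since w contains no solid charge, the line again gives 53.3%. That flask holds 59.2% of the pair, at an excess of 0.529%.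

(The data were computed with constants of no real substance, and the scatter is random.)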